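**Retrosynthetic overview**
- Target 20 ⇒ aryl aldehyde 16 + diketone 19 (boron-templated aldol condensation; 19 from 17 + 18). 16 ⇒ vinyl oxirane 14 + vanillin 15 (cis-1,4 opening under zerovalent palladium, which makes the C–OAr bond and its stereocentre). 14 ⇒ face-selective epoxidation of the cyclohexadiene 13 (α-turmerone).
- 13 ⇒ cyclohexenone 9 (ketone erased through dienyl triflate 11; side-chain enone made from the N-methoxy-N-methylamide). 9 ⇒ enal 6 + tert-butyl 3-oxopentanoate 7 by one amine-catalysed [3+3] annulation. It forms the bond C2(7)–C4(6) (future ArO–CH carbon to the ring CH that bears the side chain) and the bond C4(7)–C6(6) (C(CH3)= to the future carbinol carbon).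
- Enabling feature: in the cyclohexene ring the carbons ArO–CH, =CH and =C(CH3) are a 1,3-dinucleophile once the =CH is written as C=O (C2–C3–C4 of a 3-oxopentanoate), and the carbons CH(OH), CH2 and CH(side chain) are a 1,3-dielectrophile (C6–C5–C4 of an enal). The carbonyl is removed afterwards and both ring oxygens are added 1,4 across the resulting diene.
- Ring order: the cyclohexene ring is the only ring built (step 4); both benzene rings are bought (15, 17); the oxirane of 14 is temporary (made in step 8, opened in step 9). The side-chain stereocentre comes from (R)-citronellic acid 1.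

Key step: step 4

Remark: the 1,3-diketone of the target is a fast keto–enol equilibrium; the enol drawn is one tautomer of the product of step 11, and 19 is written in its diketo form.

**Route**

Step 1
Reactants: 1 (R)-citronellic acid [(3R)-3,7-dimethyloct-6-enoic acid]
Product: 3 (3R)-N-methoxy-N,3,7-trimethyloct-6-enamide, via acyl imidazolide 2 (not isolated)
Conditions: 1,1'-carbonyldiimidazole, CH2Cl2, 0 °C to rt; then MeNHOMe·HCl, rt
Reagents that add atoms: N,O-dimethylhydroxylamine hydrochloride, CNOC.Cl
Why: Activation of the acid as its imidazolide and aminolysis (Weinreb amide formation) leave the β-stereocentre untouched and install the acyl group that later becomes the side-chain ketone.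

Step 2
Reactants: 3 (3R)-N-methoxy-N,3,7-trimethyloct-6-enamide
Product: 5 (3R)-N-methoxy-N,3-dimethyl-6-oxohexanamide, via ozonide 4 (not isolated)
Conditions: O3, CH2Cl2, −78 °C; then PPh3, −78 °C to rt
Reagents that add atoms: ozone, [O-][O+]=O
Why: Ozonolysis with reductive cleavage of the ozonide cuts the only C=C bond to the aldehyde, and the amide is inert.

Step 3
Reactants: 5 (3R)-N-methoxy-N,3-dimethyl-6-oxohexanamide
Product: 6 (3S,4E)-N-methoxy-N,3-dimethyl-6-oxohex-4-enamide
Conditions: IBX (1.5 equiv), fluorobenzene/DMSO 2:1, 65 °C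
Reagents that add atoms: none
Why: IBX-mediated α,β-dehydrogenation of the aldehyde through its enol should give the conjugated (E)-enal under non-basic conditions that do not touch the adjacent tertiary stereocentre (its descriptor changes from R to S only because the neighbouring carbon becomes sp2).

Step 4
Reactants: 6 (3S,4E)-N-methoxy-N,3-dimethyl-6-oxohex-4-enamide; 7 tert-butyl 3-oxopentanoate
Product: 9 (3S)-N-methoxy-N-methyl-3-[(1S)-4-methyl-5-oxocyclohex-3-en-1-yl]butanamide, via Michael adduct 8 (not isolated)
Conditions: (R)-2-[diphenyl(trimethylsilyloxy)methyl]pyrrolidine (10 mol %), toluene, 0 °C to rt; then TsOH·H2O (30 mol %), toluene, 80 °C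
Reagents that add atoms: none
Why: The secondary amine condenses with 6 to the (E)-iminium ion, the enol of 7 adds through C2 to the β-carbon (C4 of 6) to give 8 after hydrolysis, and TsOH then drives the intramolecular aldol condensation of the ethyl-ketone CH2 onto the aldehyde together with loss of 2-methylpropene and CO2 from the tert-butyl β-keto ester. The closest known reaction type is the diarylprolinol-silyl-ether-catalysed Michael addition of β-keto esters to enals followed by acid-mediated aldol condensation and decarboxylation to 5-substituted cyclohex-2-enones. The six-membered ring closes in a 6-(enolendo)-exo-trig aldol step, the only enol/carbonyl pairing of the 1,5-keto aldehyde that does not give a four-membered ring, and dehydration leaves the conjugated 2-methylenone. The new ring stereocentre (C1 of the cyclohexenyl group, S) is set by the catalyst: the CPh2(OSiMe3) group of the (R)-amine blocks the Re face of the iminium β-carbon, so the nucleophile adds to the Si face, while the stereocentre at the keto-ester carbon is erased by decarboxylation. The step needs 1,4- over 1,2-addition (secured by iminium activation and the soft, doubly stabilised nucleophile), C- over O-cyclisation (the hemiacetal is reversible under acid), and retention of the side-chain stereocentre, for which the Michael stage is run cold and without acid co-catalyst so that γ-deprotonation of the iminium ion stays slow.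

Step 5
Reactants: 9 (3S)-N-methoxy-N-methyl-3-[(1S)-4-methyl-5-oxocyclohex-3-en-1-yl]butanamide
Product: 11 (3R)-3-[(2S)-4-[methoxy(methyl)amino]-4-oxobutan-2-yl]-6-methylcyclohexa-1,5-dien-1-yl trifluoromethanesulfonate, via potassium enolate 10 (not isolated)
Conditions: KN(SiMe3)2 (1.05 equiv), THF, −78 °C; then PhNTf2, −78 °C to 0 °C
Reagents that add atoms: N-phenylbis(trifluoromethanesulfonimide), O=S(=O)(N(c1ccccc1)S(=O)(=O)C(F)(F)F)C(F)(F)F
Why: Kinetic deprotonation of the enone at the α′-CH2 (cross-conjugated enolate) and O-triflation should give the 2-triflyloxy-1,3-diene, since the amide α-protons are far less acidic and no stereocentre is deprotonated.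

Step 6
Reactants: 11 (3R)-3-[(2S)-4-[methoxy(methyl)amino]-4-oxobutan-2-yl]-6-methylcyclohexa-1,5-dien-1-yl trifluoromethanesulfonate
Product: 12 (3S)-N-methoxy-N-methyl-3-[(1R)-4-methylcyclohexa-2,4-dien-1-yl]butanamide
Conditions: Pd(OAc)2 (5 mol %), PPh3 (10 mol %), HCO2H, n-Bu3N, DMF, 60 °C
Reagents that add atoms: none
Why: Oxidative addition of zerovalent palladium (formed in situ) into the C–OTf bond, formate-to-hydride exchange with loss of CO2 and reductive elimination (palladium-catalysed formate reduction of an enol triflate) replace OTf by H and leave the conjugated 1,3-diene.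

Step 7
Reactants: 12 (3S)-N-methoxy-N-methyl-3-[(1R)-4-methylcyclohexa-2,4-dien-1-yl]butanamide
Product: 13 α-turmerone, (6S)-2-methyl-6-[(1R)-4-methylcyclohexa-2,4-dien-1-yl]hept-2-en-4-one
Conditions: (CH3)2C=CHMgBr (2 equiv), THF, 0 °C; aqueous NH4Cl work-up
Reagents that add atoms: 2-methylprop-1-enylmagnesium bromide, CC(C)=C[Mg]Br
Why: Weinreb ketone synthesis, in which the alkenyl Grignard reagent adds only once because the chelated tetrahedral adduct persists until work-up, should give the side-chain enone.

Step 8
Reactants: 13 α-turmerone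
Product: 14 (6S)-2-methyl-6-[(1R,4R,6S)-1-methyl-7-oxabicyclo[4.1.0]hept-2-en-4-yl]hept-2-en-4-one
Conditions: 1,2:4,5-di-O-isopropylidene-β-L-erythro-2,3-hexodiulo-2,6-pyranose (L-fructose-derived ketone, 30 mol %), 2KHSO5·KHSO4·K2SO4, K2CO3, Bu4NHSO4 (cat.), aqueous Na2B4O7 buffer (pH 10.5), MeCN/CH2(OMe)2, 0 °C
Reagents that add atoms: potassium peroxymonosulfate, [K+].[O-]S(=O)(=O)OO
Why: In this Shi-type epoxidation the chiral dioxirane should attack the most electron-rich, trisubstituted ring alkene (the cis-disubstituted ring alkene and the conjugated enone alkene are poor substrates), the spiro transition state of the L-fructose-derived ketone is expected to deliver oxygen to the face anti to the side chain (the face the substrate itself should also prefer), which sets both oxirane stereocentres, and the basic buffer protects the labile tertiary allylic epoxide.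

Step 9
Reactants: 14 (6S)-2-methyl-6-[(1R,4R,6S)-1-methyl-7-oxabicyclo[4.1.0]hept-2-en-4-yl]hept-2-en-4-one; 15 vanillin
Product: 16 4-{[(1R,4S,6R)-4-hydroxy-3-methyl-6-[(2S)-6-methyl-4-oxohept-5-en-2-yl]cyclohex-2-en-1-yl]oxy}-3-methoxybenzaldehyde
Conditions: Pd(PPh3)4 (5 mol %), THF, 0 °C to rt
Reagents that add atoms: none
Why: In this Tsuji–Trost-type allylic etherification zerovalent palladium ionises the vinyl oxirane with inversion to a π-allyl complex whose alkoxide deprotonates vanillin, and the phenoxide attacks the distal, less substituted allyl terminus anti to palladium, so the ArO–CH centre forms with net retention, cis to the carbinol oxygen and trans to the side chain.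

Step 10
Reactants: 17 4-hydroxybenzaldehyde; 18 acetylacetone (3 equiv)
Product: 19 (5E)-6-(4-hydroxyphenyl)hex-5-ene-2,4-dione
Conditions: B2O3, B(OBu)3, n-BuNH2 (cat.), EtOAc, 70 °C; work-up with dilute aqueous HCl
Reagents that add atoms: none
Why: Boron chelation of the diketone masks C3 and directs the amine-catalysed aldol condensation to a terminal methyl, excess diketone suppressing double condensation and the (E)-alkene forming under thermodynamic control.

Step 11
Reactants: 16 4-{[(1R,4S,6R)-4-hydroxy-3-methyl-6-[(2S)-6-methyl-4-oxohept-5-en-2-yl]cyclohex-2-en-1-yl]oxy}-3-methoxybenzaldehyde; 19 (5E)-6-(4-hydroxyphenyl)hex-5-ene-2,4-dione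
Product: 20 demethoxybisabolocurcumin ether
Conditions: B2O3, B(OBu)3, n-BuNH2 (cat.), EtOAc, 60 °C; work-up with dilute aqueous AcOH at rt
Reagents that add atoms: none
Why: The same boron-templated aldol condensation should engage the remaining methyl of 19 with the aryl aldehyde (the unchelated side-chain ketone is not activated), and mild hydrolysis releases the (E,E)-curcuminoid without disturbing the allylic aryl ether or any stereocentre.

**Compound list**

1 | (R)-citronellic acid, (3R)-3,7-dimethyloct-6-enoic acid | CC(C)=CCC[C@@H](C)CC(=O)O | starting material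
2 | (3R)-1-(1H-imidazol-1-yl)-3,7-dimethyloct-6-en-1-one (acyl imidazolide, not isolated) | CC(C)=CCC[C@@H](C)CC(=O)n1ccnc1 | intermediate
3 | (3R)-N-methoxy-N,3,7-trimethyloct-6-enamide | CC(C)=CCC[C@@H](C)CC(=O)N(C)OC | intermediate
4 | (3R)-5-(5,5-dimethyl-1,2,4-trioxolan-3-yl)-N-methoxy-N,3-dimethylpentanamide (ozonide, not isolated, trioxolane epimers) | CC1(C)OOC(CC[C@@H](C)CC(=O)N(C)OC)O1 | intermediate
5 | (3R)-N-methoxy-N,3-dimethyl-6-oxohexanamide | O=CCC[C@@H](C)CC(=O)N(C)OC | intermediate
6 | (3S,4E)-N-methoxy-N,3-dimethyl-6-oxohex-4-enamide | O=C/C=C/[C@@H](C)CC(=O)N(C)OC | intermediate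
7 | tert-butyl 3-oxopentanoate | CCC(=O)CC(=O)OC(C)(C)C | starting material
8 | tert-butyl (3R)-3-[(2S)-4-[methoxy(methyl)amino]-4-oxobutan-2-yl]-5-oxo-2-propanoylpentanoate (Michael adduct, not isolated, C2 epimers) | CCC(=O)C(C(=O)OC(C)(C)C)[C@H](CC=O)[C@@H](C)CC(=O)N(C)OC | intermediate
9 | (3S)-N-methoxy-N-methyl-3-[(1S)-4-methyl-5-oxocyclohex-3-en-1-yl]butanamide | CC1=CC[C@@H](CC1=O)[C@@H](C)CC(=O)N(C)OC | intermediate
10 | potassium (3R)-3-[(2S)-4-[methoxy(methyl)amino]-4-oxobutan-2-yl]-6-methylcyclohexa-1,5-dien-1-olate (not isolated) | CC1=CC[C@@H](C=C1[O-])[C@@H](C)CC(=O)N(C)OC.[K+] | intermediate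
11 | (3R)-3-[(2S)-4-[methoxy(methyl)amino]-4-oxobutan-2-yl]-6-methylcyclohexa-1,5-dien-1-yl trifluoromethanesulfonate | CC1=CC[C@@H](C=C1OS(=O)(=O)C(F)(F)F)[C@@H](C)CC(=O)N(C)OC | intermediate
12 | (3S)-N-methoxy-N-methyl-3-[(1R)-4-methylcyclohexa-2,4-dien-1-yl]butanamide | CC1=CC[C@@H](C=C1)[C@@H](C)CC(=O)N(C)OC | intermediate
13 | α-turmerone, (6S)-2-methyl-6-[(1R)-4-methylcyclohexa-2,4-dien-1-yl]hept-2-en-4-one | CC1=CC[C@@H](C=C1)[C@@H](C)CC(=O)C=C(C)C | intermediate
14 | (6S)-2-methyl-6-[(1R,4R,6S)-1-methyl-7-oxabicyclo[4.1.0]hept-2-en-4-yl]hept-2-en-4-one | C1=C[C@@]2(C)O[C@H]2C[C@@H]1[C@@H](C)CC(=O)C=C(C)C | intermediate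
15 | vanillin, 4-hydroxy-3-methoxybenzaldehyde | COc1cc(C=O)ccc1O | starting material
16 | 4-{[(1R,4S,6R)-4-hydroxy-3-methyl-6-[(2S)-6-methyl-4-oxohept-5-en-2-yl]cyclohex-2-en-1-yl]oxy}-3-methoxybenzaldehyde | COc1cc(C=O)ccc1O[C@H]1C=C(C)[C@@H](O)C[C@@H]1[C@@H](C)CC(=O)C=C(C)C | intermediate
17 | 4-hydroxybenzaldehyde | O=Cc1ccc(O)cc1 | starting material
18 | acetylacetone, pentane-2,4-dione | CC(=O)CC(C)=O | starting material
19 | (5E)-6-(4-hydroxyphenyl)hex-5-ene-2,4-dione | CC(=O)CC(=O)/C=C/c1ccc(O)cc1 | intermediate
20 | demethoxybisabolocurcumin ether, (1E,4Z,6E)-5-hydroxy-7-(4-{[(1R,4S,6R)-4-hydroxy-3-methyl-6-[(2S)-6-methyl-4-oxohept-5-en-2-yl]cyclohex-2-en-1-yl]oxy}-3-methoxyphenyl)-1-(4-hydroxyphenyl)hepta-1,4,6-trien-3-one | COc1cc(/C=C/C(O)=C/C(=O)/C=C/c2ccc(O)cc2)ccc1O[C@H]1C=C(C)[C@@H](O)C[C@@H]1[C@@H](C)CC(=O)C=C(C)C | target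

Total step count: 11. Longest linear sequence: 10 steps (steps 1 to 9, then step 11; step 10 is a one-step side branch).

**Steps most likely to fail**

Step 8. What may go wrong: oxygen transfer to the wrong face (syn to the side chain) or to the disubstituted ring alkene, and acid- or silica-induced ring opening with aromatisation of the tertiary allylic epoxide during isolation. Fallback: put the oxirane oxygen in at the enone stage, where nucleophilic epoxidation is governed by axial attack anti to the ring substituent, and remove the carbonyl afterwards. It sets out from 9 and comes back at 14. Weitz–Scheffer epoxidation of 9 (H2O2, NaOH, MeOH, 0 °C) should give the epoxy ketone (3S)-N-methoxy-N-methyl-3-[(1S,4S,6S)-1-methyl-2-oxo-7-oxabicyclo[4.1.0]heptan-4-yl]butanamide F1 with the oxirane trans to the side chain. NaBH4 (MeOH, 0 °C) would reduce the ketone to the epoxy alcohol, the 2-hydroxy analogue of F1 (either carbinol epimer serves) F2. (CH3)2C=CHMgBr (3 equiv, THF, 0 °C) would turn the N-methoxy-N-methylamide into the enone 6-(2-hydroxy-1-methyl-7-oxabicyclo[4.1.0]heptan-4-yl)-2-methylhept-2-en-4-one F3. Dehydration of the secondary alcohol with Ph2S[OC(CF3)2Ph]2 (CH2Cl2, 0 °C) can only take a hydrogen from the ring CH2, because the other neighbour is the fully substituted oxirane carbon, and would give 14.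

Step 4. What may go wrong: erosion of the side-chain stereocentre by γ-deprotonation of the iminium ion, stalling at the O-cyclised hemiacetal, or retro-Michael reaction and epimerisation during the hot acidic aldol–decarboxylation stage. Fallback: close the ring by an intramolecular Wittig reaction, so that cyclisation occurs at room temperature under near-neutral conditions as soon as the Michael adduct forms (a Michael/Wittig [3+3] annulation, known for the parent ylide). It sets out from 6 and comes back at 9. Commercial ethyl 4-bromo-3-oxopentanoate and PPh3 (toluene, rt) would give (5-ethoxy-3,5-dioxopentan-2-yl)triphenylphosphonium bromide F4, and aqueous Na2CO3 the stabilised ylide ethyl 3-oxo-4-(triphenyl-λ5-phosphanylidene)pentanoate F5. With 6 and the amine catalyst of step 4 (CHCl3, rt) the active methylene of F5 should add to the iminium ion and the ylide carbon then close onto the aldehyde, giving ethyl (6R)-6-[(2S)-4-[methoxy(methyl)amino]-4-oxobutan-2-yl]-3-methyl-2-oxocyclohex-3-ene-1-carboxylate F6. Krapcho dealkoxycarbonylation (LiCl, wet DMSO, 130 °C) would then give 9.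

Step 11. What may go wrong: ionisation of the allylic aryl ether (loss of the phenol, then aromatisation of the ring) or dehydration of the allylic alcohol while the boron chelate is hydrolysed, and slow competing condensation at the side-chain ketone on prolonged heating. Fallback: preform and isolate the activated diketone as its difluoroboron chelate and release the product by ligand exchange instead of acid. It sets out from 16 and 19 and comes back at 20. BF3·OEt2 (CH2Cl2, rt) would convert 19 into 2,2-difluoro-4-[(E)-2-(4-hydroxyphenyl)ethenyl]-6-methyl-1,3,2-dioxaborinine (difluoroboron chelate of 19) F7. Condensation of F7 with 16 (n-BuNH2 cat., EtOAc, rt to 40 °C) would give the difluoroboron chelate of 20 F8. Na2C2O4 in aqueous MeOH at 60 °C would then remove the BF2 group and give 20.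

**Further compounds**

F1 | step 8 | (3S)-N-methoxy-N-methyl-3-[(1S,4S,6S)-1-methyl-2-oxo-7-oxabicyclo[4.1.0]heptan-4-yl]butanamide | C1C(=O)[C@@]2(C)O[C@H]2C[C@@H]1[C@@H](C)CC(=O)N(C)OC
F2 | step 8 | 2-hydroxy analogue of F1: (3S)-3-(2-hydroxy-1-methyl-7-oxabicyclo[4.1.0]heptan-4-yl)-N-methoxy-N-methylbutanamide, oxirane trans to the side chain, carbinol epimers | C1C(O)[C@@]2(C)O[C@H]2C[C@@H]1[C@@H](C)CC(=O)N(C)OC
F3 | step 8 | (6S)-6-(2-hydroxy-1-methyl-7-oxabicyclo[4.1.0]heptan-4-yl)-2-methylhept-2-en-4-one, ring stereocentres as in F2 | C1C(O)[C@@]2(C)O[C@H]2C[C@@H]1[C@@H](C)CC(=O)C=C(C)C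
F4 | step 4 | (5-ethoxy-3,5-dioxopentan-2-yl)triphenylphosphonium bromide | CCOC(=O)CC(=O)C(C)[P+](c1ccccc1)(c1ccccc1)c1ccccc1.[Br-]
F5 | step 4 | ethyl 3-oxo-4-(triphenyl-λ5-phosphanylidene)pentanoate | CCOC(=O)CC(=O)C(C)=P(c1ccccc1)(c1ccccc1)c1ccccc1
F6 | step 4 | ethyl (6R)-6-[(2S)-4-[methoxy(methyl)amino]-4-oxobutan-2-yl]-3-methyl-2-oxocyclohex-3-ene-1-carboxylate (C1 epimers) | CCOC(=O)C1C(=O)C(C)=CC[C@@H]1[C@@H](C)CC(=O)N(C)OC
F7 | step 11 | 2,2-difluoro-4-[(E)-2-(4-hydroxyphenyl)ethenyl]-6-methyl-1,3,2-dioxaborinine (difluoroboron chelate of 19) | CC1=CC(/C=C/c2ccc(O)cc2)=[O+][B-](F)(F)O1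
F8 | step 11 | difluoroboron chelate of 20 | COc1cc(/C=C/C2=CC(/C=C/c3ccc(O)cc3)=[O+][B-](F)(F)O2)ccc1O[C@H]1C=C(C)[C@@H](O)C[C@@H]1[C@@H](C)CC(=O)C=C(C)C
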